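J at 0.0660 % of the X charged looked too little to count, and that was the pitfall: the amount to hold it against was the catalyst, not X.

| setting | east | north-east | south | flask |
|---|---|---|---|---|
| X | 0.050 M | 0.050 M | 0.050 M | 0.050 M |
| Q | 1.5 equiv | 1.5 equiv | 1.5 equiv | 1.50 equiv |
| E | 0.25 mol% | 0.4 mol% | 0.18 mol% | 0.18 mol% |
| J | 33 µM | 33 µM | 16 µM | 33 µM |
| remark | run made earlier | run made earlier | run made earlier |  |

- east (time / min: G / %): 4.00: 49.8; 10.0: 75.4; 20.0: 92.8; 30.0: 99.2
- north-east (time / min: G / %): 8.00: 82.7; 15.0: 95.8; 25.0: 99.9; 30.0: 100.0
- south (time / min: G / %): 8.00: 63.7; 15.0: 80.7; 25.0: 91.9; 30.0: 95.7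

(readings scatter by 1 percentage point)

- apparent order in Q when 10 % of the X are converted (percent change of the rate of making G for one percent more Q charged)
- apparent order in E when 10 % of the X are converted (percent change of the rate of making G for one percent more E charged)

I took J for a catalyst poison that holds one E for good, so two amounts mattered, the J charged and the E charged. Their ratio is the dead share, 36.7 % in the flask, about a third of the catalyst. The working catalyst, what stays after J, predicted the south run at 0.804 of the east rate. The readings gave a similar ratio of two times, 0.800, with east at 92.8 % after 20.0 min and south at 91.9 % after 25.0 min, each reading with its scatter. For north-east against east it predicted 1.82, where the forecast read about 1.6, so I held it loosely. If the rate follows the working catalyst, the order in E is one over what remains of the charge, 1.58. No run changed Q, so I had no reckoning of my own for Q.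

The forecast gave 0.6 in Q (0.25 to 1) and 1.3 in E (0.95 to 1.65), lower than my figure, in its words: “Reducing free E steepens the E dependence above 1, to about 1.3.”

The flask gave 0.87 in Q and 1.6 in E.

    L ⇌ E + G (K = 0.0110 M, k = 1100 s⁻¹)
    E + J → Z (k = 7700 M⁻¹ s⁻¹)
    X + D ⇌ L (K = 77.0 M⁻¹, k = 250 M⁻¹ s⁻¹)
    Q + E → D (k = 59.0 M⁻¹ s⁻¹)

At the start of the flask, Q took up E 17 times faster than J did. Even so, by 2.50 min J in the flask was down to 0 % and Z held 36.7 % of the catalyst. With twice the E of the flask and the same J, a dead share of 36.7 % makes the working catalyst grow by a factor of 2.58, and the simulated rate grows by a factor of 2.57.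

Readings and results were generated by integration from invented constants; scatter was added.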